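**Conventions.** Rings are lettered A to G from the 2,4,6-trihydroxyphenyl end. On rings B, C, E and F, position 1 is the ether carbon flanked by two C–H and position 4 the ether carbon flanked by two oxygenated carbons. A1 and G1 are the ether carbons of the end rings. On ring D, D1 bears the oxygen to ring C, D6 the oxygen to ring E, and D2 is the only C–H. "EFG aryloxy" means the 4-[3,5-dimethoxy-4-(3,4,5-trimethoxyphenoxy)phenoxy]-3,5-dimethoxyphenoxy group. Compound numbers are those of the steps and of the compound list.

**Remark (assumption).** The tertiary oxygen of the cyclobutenone is carried as its methyl ether instead of a free hydroxyl, so ring D emerges as a mono-phenol free only at D1; compounds 2 and 9 are taken as purchasable.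

## Analysis of the target

Compound 30 (C42H30O23) is a linear chain of seven benzene rings joined only by six diaryl ether oxygens; it carries seventeen free phenolic hydroxyls and has no stereocentre, so every selectivity question is one of regiochemistry. Reading from ring G to ring A, the oxygen on position 1 of each ring is bound to a carbon of the next ring that lies between two oxygenated carbons (G1–O–F4, F1–O–E4, E1–O–D6, D1–O–C4, C1–O–B4, B1–O–A1). Ring D is the exception in substitution: D3, D4, D5, D6 and D1 are five contiguous oxygenated carbons (three hydroxyls, then the two ether oxygens ortho to each other) and D2 is the only C–H. The free polyphenol, above all the pyrogallol unit of ring G and the trihydroxylated ring D, is easily oxidised in air once deprotonated, so the hydroxyls must stay masked to the end and the last step must be non-oxidative. The difficulty is twofold: six ethers that each involve a doubly flanked carbon, and ring D, where an arylation approach would have to tell five neighbouring oxygens apart and form the D6–O–E1 ether at the most crowded phenol of a very electron-rich ring. The strategy rests on the fact that D4, D5, D6 and D1 can be the four carbons of a squaric acid derivative, each already bound to oxygen, while D3 (oxygenated) and D2 (C–H) can come from a 1-methoxyvinyl group. Closing the D1–D2 bond then gives ring D with every substituent placed by connectivity.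

## Retrosynthetic reasoning

**30 ⇒ 29.** The last operation is the cleavage of sixteen O–CH3 bonds of 29. Methyl is the one protecting group that survives everything upstream (carbonate base at 120 °C, peracid, an organolithium, thermolysis at 110 °C), and it arrives with the building blocks 1, 2 and 14. The price is one Lewis-acidic step at the end, acceptable because the molecule has no stereocentre and its diaryl ethers offer no alkyl carbon for cleavage.

**29 ⇒ 20 + three equivalents of 2.** The ethers A1–O, B4–O and C4–O are cut on the side of the flanked carbon. That carbon can then be the electrophile: in 2 it bears fluorine para to a formyl group, and the unhindered position-1 phenol of the growing chain is the nucleophile. The formyl group is afterwards exchanged for hydroxyl by oxidative aryl migration, which regenerates a position-1 phenol for the next cycle (21, 23, 24, 26, 27 on the way). Cutting on the other side would require a doubly flanked phenol to attack an unactivated carbon.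

**20 ⇒ 17 (key disconnection).** Ring D is opened at the D1–D2 carbon–carbon bond. This traces the pentaoxygenated arene to cyclobutenone 17, whose four ring carbons become D1, D6, D5, D4 and whose 1-methoxyvinyl group supplies D3 and D2. Cutting here avoids any differentiation of five adjacent oxygens on a finished arene, because each oxygen is placed by the identity of the carbon it sits on in 17. The forward reaction must open the four-membered ring to a dienylketene with the vinyl group turned toward the ketene, close the six-membered ring and aromatise.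

**17 ⇒ 13 + 14.** The bond between the future D4 and D3 (cyclobutenone C4 to vinyl carbon) and the O–CH3 bond on the C4 oxygen are cut. Forward, the lithiated vinyl ether 15 from 14 must add to only one of the two carbonyls of 13, the one next to the methoxy-bearing carbon, and the resulting alkoxide 16 is methylated in the same flask. Capping this oxygen means 20 appears with D1 as its only free hydroxyl; a free carbinol would come through as a second phenol at D4, demanding site-selective arylation of an air-sensitive dihydroxyarene.

**13 ⇒ 8 + 11; 11 ⇒ 10 ⇒ 9.** The D6–O bond, the most hindered ether of the target, is cut at the squarate stage, where it is an addition–elimination at a vinylogous acid chloride carbon and not an arylation of a crowded phenol. A chloride is used as the leaving group because a phenoxide cannot displace methoxide from a dialkyl squarate against the leaving-group order. The ester chloride 11 comes from squaric acid 9 via dichloride 10.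

**8 ⇒ 1 + two equivalents of 2.** The E4–O and F4–O bonds are cut exactly as in the second paragraph, so that 8 arises from 1 by two cycles of fluoride displacement and formyl-to-hydroxyl exchange (3, 5, 6 on the way). One building block thus serves five of the seven rings.

## Alternatives that were turned down

**Alternative 1:** Both ether bonds of ring C (C1–O toward ring B, C4–O toward ring D) are cut at once. Ring C becomes a doubly electrophilic dichloroarene activated as its cyclopentadienylruthenium cation A1, [CpRu(2,5-dichloro-1,3-dimethoxybenzene)]PF6 (divalent ruthenium). In the forward key step, the phenoxide of the AB dimer A2 (hydroxyl at B4) displaces the unhindered chloride of A1 in one flask. The phenoxide of a ring D unit A3 (hydroxyl at D1, benzyloxy at D6) then displaces the chloride between the two methoxy groups, giving the ruthenium complex A4 of the protected ABCD tetramer.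
- For it: metal activation makes an electron-rich chloroarene a strong SNAr electrophile that should react near room temperature even at a flanked carbon. Joining three pieces in one operation is more convergent than anything in the chosen route, whose longest linear sequence is clearly longer; on convergence this alternative is stronger.
- Against it: the cationic fragment is stoichiometric and must be put on and photolysed off, and the order of the two substitutions depends wholly on the rate gap between the two chlorides. Above all, the step does not touch the real problem: A3 still has to be made with five differentiated oxygens. After debenzylation, the trimer must be attached at D6, a phenol wedged between the D1 aryloxy and D5 methoxy groups, to an E1 carbon that is not activated. The fluoroaldehyde logic cannot be used there, because it would connect through the flanked carbon and give ring E the wrong orientation.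
- Comparison: the chosen strategy gives up convergence, but forms the D6–O–E1 bond on a four-membered, acid-chloride-like carbon before ring D exists and fixes the oxygenation pattern by connectivity and not by selective protection.

**Alternative 2:** The A1–A2 carbon–carbon bond of ring A is cut, unfolding the terminal phloroglucinol ring into a triketide chain, the 6-aryloxy-3,5-dioxohexanoate A5. In the forward key step, under a methoxide base, the aryloxy-bearing carbon (C6) attacks the ester carbonyl (C1) in an intramolecular Claisen condensation, and the cyclic trione enolises to the 2-aryloxyphloroglucinol A6 (AB dimer, benzyloxy at B4).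
- For it: it mirrors the biogenesis of phloroglucinol, uses cheap acyclic material and delivers ring A with three free hydroxyls, so three fewer methyl ethers would need cleaving at the end. On that point it is better than the chosen route.
- Against it: the required nucleophile is the least acidic of the three methylene groups; C4 and C2 are deprotonated first. 3,5-Dioxo esters also tend to lactonise through the C5 enol oxygen to a 4-hydroxy-2-pyranone, so the mode of cyclisation is in doubt. The ring it builds is the easiest one in the molecule (ring A costs two routine steps from 26 in the chosen route). A free triol appears at the start of a long sequence and would have to be masked again. The chain would then have to grow from B4, a doubly flanked phenol, toward an unactivated C1 carbon, the reverse of the polarity that makes the fluoroaldehyde iteration work. Ring D is left untouched.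
- Comparison: the chosen strategy spends its one ring-forming event on the ring that cannot be bought.

**Alternative 3:** The G1–O and F1–O ether bonds of the EFG trimer are traced back to ester linkages, i.e. to the depside A7, assembled by two esterifications of gallic- and syringic-acid-type units. In the forward key step, a zerovalent nickel catalyst with a bulky, electron-rich diphosphine inserts into each acyl C–O bond, extrudes CO and reductively eliminates the diaryl ether. A7 thus loses two molecules of CO and contracts to the benzyl-protected EFG trimer A8.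
- For it: esterification is far easier than SNAr at a flanked carbon, the acids are feedstock chemicals, and two ether bonds arise in one catalytic step. A8 could be reached in about three operations against four for 8, so on step count for this fragment the alternative is at least as good.
- Against it: decarbonylative etherification is dependable for esters of azine carboxylic acids and electron-poor aroyl groups. Here both aroyl groups are electron-rich trialkoxybenzoyl units (slow oxidative addition), and both aryloxide partners are 2,6-dimethoxy-substituted (crowded reductive elimination). The same low-valent nickel can insert into aryl–OMe bonds, of which A7 has seven. Two such events must succeed on one molecule without aryloxide exchange. It also addresses only the trimer and not ring D.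
- Comparison: the chosen strategy keeps the routine part routine and places its single uncertain step where the structural problem is.

Key step: step 9

## Route

Step 1
Reactants: 1 3,4,5-trimethoxyphenol (ring G); 2 4-fluoro-3,5-dimethoxybenzaldehyde
Product: 3 3,5-dimethoxy-4-(3,4,5-trimethoxyphenoxy)benzaldehyde (FG aldehyde)
Conditions: Cs2CO3, DMSO, 120 °C
Reagents that add atoms: none
Why: SNAr by addition–elimination: the phenoxide of 1 adds at C4 of 2, where the Meisenheimer charge is taken up by the para formyl group, and fluoride leaves; fluorine is small enough to let the nucleophile in between the two methoxy groups, and the product has no further leaving group.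

Step 2
Reactants: 3 FG aldehyde
Product: 5 3,5-dimethoxy-4-(3,4,5-trimethoxyphenoxy)phenol (FG phenol), via FG aryl formate 4 (not isolated)
Conditions: mCPBA, CH2Cl2, 0 °C → rt; then Et3N (cat.), MeOH, rt
Reagents that add atoms: 3-chloroperoxybenzoic acid (mCPBA), OOC(=O)c1cccc(Cl)c1
Why: Baeyer–Villiger oxidation (Dakin type): in the Criegee adduct the electron-rich, para-aryloxy-substituted aryl group migrates in preference to hydrogen to give formate 4, which amine-catalysed methanolysis cleaves to the phenol; methyl and diaryl ethers are inert to the peracid at this temperature.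

Step 3
Reactants: 5 FG phenol; 2 4-fluoro-3,5-dimethoxybenzaldehyde
Product: 6 4-[3,5-dimethoxy-4-(3,4,5-trimethoxyphenoxy)phenoxy]-3,5-dimethoxybenzaldehyde (EFG aldehyde)
Conditions: Cs2CO3, DMSO, 120 °C
Reagents that add atoms: none
Why: Second SNAr of the same kind as step 1; the hydroxyl of 5 has two ortho C–H neighbours, so the nucleophile is unhindered although larger.

Step 4
Reactants: 6 EFG aldehyde
Product: 8 4-[3,5-dimethoxy-4-(3,4,5-trimethoxyphenoxy)phenoxy]-3,5-dimethoxyphenol (EFG phenol), via EFG aryl formate 7 (not isolated)
Conditions: mCPBA, CH2Cl2, 0 °C → rt; then Et3N (cat.), MeOH, rt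
Reagents that add atoms: 3-chloroperoxybenzoic acid (mCPBA), OOC(=O)c1cccc(Cl)c1
Why: Baeyer–Villiger oxidation with aryl migration and formate methanolysis, as in step 2.

Step 5
Reactants: 9 squaric acid
Product: 10 squaric acid dichloride (3,4-dichlorocyclobut-3-ene-1,2-dione)
Conditions: (COCl)2, DMF (cat.), CH2Cl2, 0 → 40 °C
Reagents that add atoms: oxalyl chloride, ClC(=O)C(=O)Cl
Why: Vilsmeier-type activation converts both vinylogous carboxylic acid hydroxyls of 9 into chlorides; this is the standard preparation of the dichloride.

Step 6
Reactants: 10 squaric acid dichloride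
Product: 11 3-chloro-4-methoxycyclobut-3-ene-1,2-dione
Conditions: MeOH (1.0 equiv), Et2O, 0 °C → rt
Reagents that add atoms: methanol, CO
Why: Alcoholysis of a vinylogous acid chloride by addition–elimination; the methoxy group introduced first donates into the enedione and deactivates the remaining C–Cl, so one equivalent of methanol should stop at the ester chloride.

Step 7
Reactants: 8 EFG phenol; 11 3-chloro-4-methoxycyclobut-3-ene-1,2-dione
Product: 13 3-(EFG aryloxy)-4-methoxycyclobut-3-ene-1,2-dione, via sodium phenoxide 12 (not isolated)
Conditions: NaH (1.0 equiv), THF, 0 °C; then 11, THF, −78 → 0 °C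
Reagents that add atoms: none
Why: Addition–elimination at the chlorine-bearing carbon of 11: chloride is a far better leaving group than methoxide, so phenoxide 12 should replace chlorine only, and an aryloxide cannot displace the poorer leaving group methoxide from the product. Preforming the sodium salt keeps amines and water away from the moisture-sensitive aryl squarate.

Step 8
Reactants: 13 3-(EFG aryloxy)-4-methoxycyclobut-3-ene-1,2-dione; 14 methyl vinyl ether
Product: 17 racemic 2-(EFG aryloxy)-3,4-dimethoxy-4-(1-methoxyvinyl)cyclobut-2-en-1-one, via 1-methoxyvinyllithium 15 (not isolated), via lithium alkoxide 16 (not isolated)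
Conditions: 14, t-BuLi, THF, −78 → 0 °C; cannulate into 13, THF, −78 °C; then MeOTf, −78 → −20 °C
Reagents that add atoms: methyl trifluoromethanesulfonate (MeOTf), COS(=O)(=O)C(F)(F)F
Why: Alpha-lithiation of the vinyl ether gives the acyl anion equivalent 15, which adds 1,2 to the squarate at −78 °C as organolithiums do with squaric esters; the carbonyl next to C–OMe is the more electrophilic and less shielded one, being only the vinylogous ester of the weak aryloxy donor, and attack there leaves the stronger methoxy vinylogous ester intact. The lithium alkoxide 16 is O-methylated in the flask by MeOTf; the new quaternary stereocentre forms without control (racemic) and is destroyed in step 9.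

Step 9
Reactants: 17 racemic 2-(EFG aryloxy)-3,4-dimethoxy-4-(1-methoxyvinyl)cyclobut-2-en-1-one
Product: 20 2-(EFG aryloxy)-3,4,5-trimethoxyphenol (DEFG phenol; free hydroxyl at D1; methoxy at D3 D4 D5), via dienylketene 18 (not isolated), via cyclohexadienone 19 (not isolated)
Conditions: toluene (degassed, base-washed glassware), 110 °C, Ar
Reagents that add atoms: none
Why: Heating opens the cyclobutenone by thermal conrotatory 4-pi electrocyclic cleavage of the C1–C4 bond, the C4 methoxy group (the stronger donor) rotating outward and the 1-methoxyvinyl group inward, which gives the (Z)-dienylketene 18. The ketene carbon then bonds to the vinyl CH2 terminus in a thermal disrotatory 6-pi electrocyclisation, which closes the six-membered ring D by forming the D1–D2 carbon–carbon bond and gives the cyclohexa-2,4-dienone 19. A proton shift from the ring CH2 (D2) to the carbonyl oxygen aromatises 19 to phenol 20, an irreversible step that pulls the sequence forward. The closest known reaction type is the Moore rearrangement of 4-alkenyl-4-hydroxy- and 4-alkoxycyclobutenones derived from squaric esters, which gives hydroquinones and their monoethers. No stereocentre is formed and the single stereocentre of racemic 17 disappears. The selectivity needed is torquoselectivity (vinyl inward), secured by the strong outward preference of the C4 oxygen substituent; because that oxygen is methylated, lactonisation of the ketene by a free hydroxyl is excluded. All six ring positions follow from connectivity: ketene oxygen to D1 (free OH), squarate carbons to D6 (EFG aryloxy), D5 and D4 (OMe), vinyl carbons to D3 (OMe) and D2 (H).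

Step 10
Reactants: 20 DEFG phenol; 2 4-fluoro-3,5-dimethoxybenzaldehyde
Product: 21 3,5-dimethoxy-4-[3,4,5-trimethoxy-2-(EFG aryloxy)phenoxy]benzaldehyde (CDEFG aldehyde)
Conditions: Cs2CO3, DMSO, 120 °C
Reagents that add atoms: none
Why: SNAr as in step 1; 20 has a single free hydroxyl (D1), so no choice between ring D oxygens arises, and the fully O-methylated ring D is not exposed to base as an oxidisable dihydroxyarene.

Step 11
Reactants: 21 CDEFG aldehyde
Product: 23 3,5-dimethoxy-4-[3,4,5-trimethoxy-2-(EFG aryloxy)phenoxy]phenol (CDEFG phenol), via CDEFG aryl formate 22 (not isolated)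
Conditions: mCPBA (1.1 equiv), CH2Cl2, 0 °C → rt; then Et3N (cat.), MeOH, rt
Reagents that add atoms: 3-chloroperoxybenzoic acid (mCPBA), OOC(=O)c1cccc(Cl)c1
Why: Baeyer–Villiger oxidation as in step 2; addition of the peracid to the aldehyde is much faster than oxidation of the ether-substituted rings, so a small excess at 0 °C should touch ring C only.

Step 12
Reactants: 23 CDEFG phenol; 2 4-fluoro-3,5-dimethoxybenzaldehyde
Product: 24 4-{3,5-dimethoxy-4-[3,4,5-trimethoxy-2-(EFG aryloxy)phenoxy]phenoxy}-3,5-dimethoxybenzaldehyde (BCDEFG aldehyde)
Conditions: Cs2CO3, DMSO, 120 °C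
Reagents that add atoms: none
Why: SNAr as in step 3, with an unhindered position-1 phenoxide; attack of the phenoxide on the formyl-activated ring of the product would only exchange identical aryloxy groups.

Step 13
Reactants: 24 BCDEFG aldehyde
Product: 26 4-{3,5-dimethoxy-4-[3,4,5-trimethoxy-2-(EFG aryloxy)phenoxy]phenoxy}-3,5-dimethoxyphenol (BCDEFG phenol), via BCDEFG aryl formate 25 (not isolated)
Conditions: mCPBA (1.1 equiv), CH2Cl2, 0 °C → rt; then Et3N (cat.), MeOH, rt
Reagents that add atoms: 3-chloroperoxybenzoic acid (mCPBA), OOC(=O)c1cccc(Cl)c1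
Why: Baeyer–Villiger oxidation and formate methanolysis, as in step 2.

Step 14
Reactants: 26 BCDEFG phenol; 2 4-fluoro-3,5-dimethoxybenzaldehyde
Product: 27 4-(4-{3,5-dimethoxy-4-[3,4,5-trimethoxy-2-(EFG aryloxy)phenoxy]phenoxy}-3,5-dimethoxyphenoxy)-3,5-dimethoxybenzaldehyde (ABCDEFG aldehyde)
Conditions: Cs2CO3, DMSO, 120 °C
Reagents that add atoms: none
Why: SNAr as in step 3; it places ring A with its two flanking methoxy groups and the formyl group at the future A4 hydroxyl.

Step 15
Reactants: 27 ABCDEFG aldehyde
Product: 29 hexadeca-O-methyl heptamer phenol (free hydroxyl at A4), via heptamer aryl formate 28 (not isolated)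
Conditions: mCPBA (1.1 equiv), CH2Cl2, 0 °C → rt; then Et3N (cat.), MeOH, rt
Reagents that add atoms: 3-chloroperoxybenzoic acid (mCPBA), OOC(=O)c1cccc(Cl)c1
Why: Baeyer–Villiger oxidation and formate methanolysis, as in step 2; it turns the last formyl group into the A4 oxygen.

Step 16
Reactants: 29 hexadeca-O-methyl heptamer phenol
Product: 30 CNP0304148.0 (heptadecahydroxy heptamer)
Conditions: BBr3 (excess), CH2Cl2, −78 °C → rt; then MeOH, H2O, Ar
Reagents that add atoms: none
Why: Lewis acid-mediated ether cleavage: BBr3 coordinates each methoxy oxygen and bromide attacks the methyl carbon (SN2), giving aryl borates that methanol and water hydrolyse; the diaryl ether oxygens offer no sp3 carbon to bromide and should survive. Reaction and work-up are kept under argon and free of base because the product is air-sensitive.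

## Compound list

1 | 3,4,5-trimethoxyphenol | COc1cc(O)cc(OC)c1OC | starting material
2 | 4-fluoro-3,5-dimethoxybenzaldehyde | COc1cc(C=O)cc(OC)c1F | starting material
3 | 3,5-dimethoxy-4-(3,4,5-trimethoxyphenoxy)benzaldehyde (FG aldehyde) | O=Cc1cc(OC)c(Oc2cc(OC)c(OC)c(OC)c2)c(OC)c1 | intermediate
4 | 3,5-dimethoxy-4-(3,4,5-trimethoxyphenoxy)phenyl formate (FG aryl formate, formed in the flask) | O=COc1cc(OC)c(Oc2cc(OC)c(OC)c(OC)c2)c(OC)c1 | intermediate
5 | 3,5-dimethoxy-4-(3,4,5-trimethoxyphenoxy)phenol (FG phenol) | Oc1cc(OC)c(Oc2cc(OC)c(OC)c(OC)c2)c(OC)c1 | intermediate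
6 | 4-[3,5-dimethoxy-4-(3,4,5-trimethoxyphenoxy)phenoxy]-3,5-dimethoxybenzaldehyde (EFG aldehyde) | O=Cc1cc(OC)c(Oc2cc(OC)c(Oc3cc(OC)c(OC)c(OC)c3)c(OC)c2)c(OC)c1 | intermediate
7 | 4-[3,5-dimethoxy-4-(3,4,5-trimethoxyphenoxy)phenoxy]-3,5-dimethoxyphenyl formate (EFG aryl formate, formed in the flask) | O=COc1cc(OC)c(Oc2cc(OC)c(Oc3cc(OC)c(OC)c(OC)c3)c(OC)c2)c(OC)c1 | intermediate
8 | 4-[3,5-dimethoxy-4-(3,4,5-trimethoxyphenoxy)phenoxy]-3,5-dimethoxyphenol (EFG phenol, hydroxyl at E1) | Oc1cc(OC)c(Oc2cc(OC)c(Oc3cc(OC)c(OC)c(OC)c3)c(OC)c2)c(OC)c1 | intermediate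
9 | squaric acid (3,4-dihydroxycyclobut-3-ene-1,2-dione) | OC1=C(O)C(=O)C1=O | starting material
10 | squaric acid dichloride (3,4-dichlorocyclobut-3-ene-1,2-dione) | ClC1=C(Cl)C(=O)C1=O | intermediate
11 | 3-chloro-4-methoxycyclobut-3-ene-1,2-dione | COC1=C(Cl)C(=O)C1=O | intermediate
12 | sodium salt of EFG phenol 8 (formed in the flask) | [Na+].[O-]c1cc(OC)c(Oc2cc(OC)c(Oc3cc(OC)c(OC)c(OC)c3)c(OC)c2)c(OC)c1 | intermediate
13 | 3-(EFG aryloxy)-4-methoxycyclobut-3-ene-1,2-dione | COC1=C(Oc2cc(OC)c(Oc3cc(OC)c(Oc4cc(OC)c(OC)c(OC)c4)c(OC)c3)c(OC)c2)C(=O)C1=O | intermediate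
14 | methyl vinyl ether | COC=C | starting material
15 | 1-methoxyvinyllithium (formed in the flask) | [Li]C(=C)OC | intermediate
16 | racemic lithium 2-(EFG aryloxy)-3-methoxy-1-(1-methoxyvinyl)-4-oxocyclobut-2-en-1-olate (formed in the flask) | [Li+].C=C(OC)C1([O-])C(OC)=C(Oc2cc(OC)c(Oc3cc(OC)c(Oc4cc(OC)c(OC)c(OC)c4)c(OC)c3)c(OC)c2)C1=O | intermediate
17 | racemic 2-(EFG aryloxy)-3,4-dimethoxy-4-(1-methoxyvinyl)cyclobut-2-en-1-one | C=C(OC)C1(OC)C(OC)=C(Oc2cc(OC)c(Oc3cc(OC)c(Oc4cc(OC)c(OC)c(OC)c4)c(OC)c3)c(OC)c2)C1=O | intermediate
18 | (Z)-2-(EFG aryloxy)-3,4,5-trimethoxyhexa-1,3,5-trien-1-one (dienylketene, formed in the flask) | O=C=C(Oc1cc(OC)c(Oc2cc(OC)c(Oc3cc(OC)c(OC)c(OC)c3)c(OC)c2)c(OC)c1)/C(OC)=C(/OC)C(OC)=C | intermediate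
19 | 2-(EFG aryloxy)-3,4,5-trimethoxycyclohexa-2,4-dien-1-one (formed in the flask) | O=C1CC(OC)=C(OC)C(OC)=C1Oc1cc(OC)c(Oc2cc(OC)c(Oc3cc(OC)c(OC)c(OC)c3)c(OC)c2)c(OC)c1 | intermediate
20 | 2-(EFG aryloxy)-3,4,5-trimethoxyphenol (DEFG phenol, hydroxyl at D1) | Oc1cc(OC)c(OC)c(OC)c1Oc1cc(OC)c(Oc2cc(OC)c(Oc3cc(OC)c(OC)c(OC)c3)c(OC)c2)c(OC)c1 | intermediate
21 | 3,5-dimethoxy-4-[3,4,5-trimethoxy-2-(EFG aryloxy)phenoxy]benzaldehyde (CDEFG aldehyde) | O=Cc1cc(OC)c(Oc2cc(OC)c(OC)c(OC)c2Oc2cc(OC)c(Oc3cc(OC)c(Oc4cc(OC)c(OC)c(OC)c4)c(OC)c3)c(OC)c2)c(OC)c1 | intermediate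
22 | 3,5-dimethoxy-4-[3,4,5-trimethoxy-2-(EFG aryloxy)phenoxy]phenyl formate (formed in the flask) | O=COc1cc(OC)c(Oc2cc(OC)c(OC)c(OC)c2Oc2cc(OC)c(Oc3cc(OC)c(Oc4cc(OC)c(OC)c(OC)c4)c(OC)c3)c(OC)c2)c(OC)c1 | intermediate
23 | 3,5-dimethoxy-4-[3,4,5-trimethoxy-2-(EFG aryloxy)phenoxy]phenol (CDEFG phenol) | Oc1cc(OC)c(Oc2cc(OC)c(OC)c(OC)c2Oc2cc(OC)c(Oc3cc(OC)c(Oc4cc(OC)c(OC)c(OC)c4)c(OC)c3)c(OC)c2)c(OC)c1 | intermediate
24 | 4-{3,5-dimethoxy-4-[3,4,5-trimethoxy-2-(EFG aryloxy)phenoxy]phenoxy}-3,5-dimethoxybenzaldehyde (BCDEFG aldehyde) | O=Cc1cc(OC)c(Oc2cc(OC)c(Oc3cc(OC)c(OC)c(OC)c3Oc3cc(OC)c(Oc4cc(OC)c(Oc5cc(OC)c(OC)c(OC)c5)c(OC)c4)c(OC)c3)c(OC)c2)c(OC)c1 | intermediate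
25 | 4-{3,5-dimethoxy-4-[3,4,5-trimethoxy-2-(EFG aryloxy)phenoxy]phenoxy}-3,5-dimethoxyphenyl formate (formed in the flask) | O=COc1cc(OC)c(Oc2cc(OC)c(Oc3cc(OC)c(OC)c(OC)c3Oc3cc(OC)c(Oc4cc(OC)c(Oc5cc(OC)c(OC)c(OC)c5)c(OC)c4)c(OC)c3)c(OC)c2)c(OC)c1 | intermediate
26 | 4-{3,5-dimethoxy-4-[3,4,5-trimethoxy-2-(EFG aryloxy)phenoxy]phenoxy}-3,5-dimethoxyphenol (BCDEFG phenol) | Oc1cc(OC)c(Oc2cc(OC)c(Oc3cc(OC)c(OC)c(OC)c3Oc3cc(OC)c(Oc4cc(OC)c(Oc5cc(OC)c(OC)c(OC)c5)c(OC)c4)c(OC)c3)c(OC)c2)c(OC)c1 | intermediate
27 | 4-(4-{3,5-dimethoxy-4-[3,4,5-trimethoxy-2-(EFG aryloxy)phenoxy]phenoxy}-3,5-dimethoxyphenoxy)-3,5-dimethoxybenzaldehyde (ABCDEFG aldehyde) | O=Cc1cc(OC)c(Oc2cc(OC)c(Oc3cc(OC)c(Oc4cc(OC)c(OC)c(OC)c4Oc4cc(OC)c(Oc5cc(OC)c(Oc6cc(OC)c(OC)c(OC)c6)c(OC)c5)c(OC)c4)c(OC)c3)c(OC)c2)c(OC)c1 | intermediate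
28 | formate ester of heptamer phenol 29 at A4 (formed in the flask) | O=COc1cc(OC)c(Oc2cc(OC)c(Oc3cc(OC)c(Oc4cc(OC)c(OC)c(OC)c4Oc4cc(OC)c(Oc5cc(OC)c(Oc6cc(OC)c(OC)c(OC)c6)c(OC)c5)c(OC)c4)c(OC)c3)c(OC)c2)c(OC)c1 | intermediate
29 | hexadeca-O-methyl heptamer phenol (all hydroxyls of 30 methylated except A4) | Oc1cc(OC)c(Oc2cc(OC)c(Oc3cc(OC)c(Oc4cc(OC)c(OC)c(OC)c4Oc4cc(OC)c(Oc5cc(OC)c(Oc6cc(OC)c(OC)c(OC)c6)c(OC)c5)c(OC)c4)c(OC)c3)c(OC)c2)c(OC)c1 | intermediate
30 | CNP0304148.0, heptadecahydroxy heptamer (rings linked A1–O–B1, B4–O–C1, C4–O–D1, D6–O–E1, E4–O–F1, F4–O–G1) | Oc1cc(O)c(Oc2cc(O)c(Oc3cc(O)c(Oc4cc(O)c(O)c(O)c4Oc4cc(O)c(Oc5cc(O)c(Oc6cc(O)c(O)c(O)c6)c(O)c5)c(O)c4)c(O)c3)c(O)c2)c(O)c1 | target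

## Step count and least certain steps

Total step count: 16. Longest linear sequence: 14 steps (steps 1–4 and 7–16, from 1 through 3, 5, 6, 8, 13, 17, 20, 21, 23, 24, 26, 27, 29 to 30). The squarate branch 9 → 10 → 11 (steps 5 and 6) joins at step 7.

**Step 9 (key step).** The most likely failure is loss of the 1-methoxyvinyl enol ether by adventitious acid before the ring opens, or capture of the ketene by traces of water; either diverts material from the electrocyclisation. The aryloxy group on the ketene carbon may also raise the temperature needed for opening, so that prolonged heating erodes the electron-rich product. The fallback abandons the ring construction. It sets out from 8, which is coupled with 2-bromo-3,4,5-trimethoxybenzaldehyde in an Ullmann ether synthesis (CuI, N,N-dimethylglycine, Cs2CO3, dioxane, 100 °C) to give 3,4,5-trimethoxy-2-(EFG aryloxy)benzaldehyde F1. Baeyer–Villiger oxidation with mCPBA then gives 3,4,5-trimethoxy-2-(EFG aryloxy)phenyl formate F2, and methanolysis (Et3N, MeOH) returns to the route at 20. The cost is a coupling at a carbon flanked by formyl and methoxy groups.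

**Step 8.** Three processes may interfere. The first is competing attack at the other carbonyl, or addition–elimination that expels the aryloxide, since the two carbonyls differ only in the donor strength of OMe against OAr. The second is incomplete O-methylation of the hindered lithium alkoxide, or its anion-accelerated ring opening if the mixture must be warmed to complete the methylation. The third is loss of the enol ether on work-up. The fallback sets out from 13: the addition is quenched at −78 °C with aqueous NH4Cl to give the racemic alcohol 2-(EFG aryloxy)-4-hydroxy-3-methoxy-4-(1-methoxyvinyl)cyclobut-2-en-1-one F3. This is purified on base-washed silica and methylated under neutral conditions (MeI, Ag2O, MeCN, rt), which returns to the route at 17. If site selectivity and not methylation is what fails, the detour described for step 9 (8 to 20 through F1 and F2) bypasses the squarate altogether.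

**Step 10.** Addition to the fluoroarene may be slow because both partners are crowded (an ortho EFG aryloxy group on the nucleophile, two ortho methoxy groups on the electrophile); long heating in base then degrades the aldehyde. The fallback sets out from 20 and replaces SNAr with a palladium-catalysed C–O coupling with 4-bromo-3,5-dimethoxybenzaldehyde (Pd(OAc)2, t-BuXPhos, K3PO4, toluene, 100 °C). Oxidative addition is helped by the para formyl group and reductive elimination from the bulky phosphine complex tolerates ortho substituents. It comes back at 21 directly and makes no compound outside the compound list (F0).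

**Step 16.** Cleavage of sixteen ethers may stop short at crowded methoxy groups as aryl borates precipitate, and the free polyphenol may degrade oxidatively during isolation. The fallback sets out from 29: after the BBr3 treatment and methanol quench, the crude polyphenol is not isolated but acetylated (Ac2O, pyridine, rt) to the heptadecaacetate of 30, F4. F4 is air-stable and can be separated on silica from incompletely demethylated material. Deacetylation with hydrazine hydrate (N2H4·H2O, MeCN/MeOH, 0 °C → rt, Ar), which is non-oxidising, then releases 30.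

## Further compounds

F1 | step 9 | 3,4,5-trimethoxy-2-(EFG aryloxy)benzaldehyde | O=Cc1cc(OC)c(OC)c(OC)c1Oc1cc(OC)c(Oc2cc(OC)c(Oc3cc(OC)c(OC)c(OC)c3)c(OC)c2)c(OC)c1
F2 | step 9 | 3,4,5-trimethoxy-2-(EFG aryloxy)phenyl formate | O=COc1cc(OC)c(OC)c(OC)c1Oc1cc(OC)c(Oc2cc(OC)c(Oc3cc(OC)c(OC)c(OC)c3)c(OC)c2)c(OC)c1
F3 | step 8 | racemic 2-(EFG aryloxy)-4-hydroxy-3-methoxy-4-(1-methoxyvinyl)cyclobut-2-en-1-one | C=C(OC)C1(O)C(OC)=C(Oc2cc(OC)c(Oc3cc(OC)c(Oc4cc(OC)c(OC)c(OC)c4)c(OC)c3)c(OC)c2)C1=O
F0 | step 10 | none | none
F4 | step 16 | heptadecaacetate of 30 | CC(=O)Oc1cc(OC(C)=O)c(Oc2cc(OC(C)=O)c(Oc3cc(OC(C)=O)c(Oc4cc(OC(C)=O)c(OC(C)=O)c(OC(C)=O)c4Oc4cc(OC(C)=O)c(Oc5cc(OC(C)=O)c(Oc6cc(OC(C)=O)c(OC(C)=O)c(OC(C)=O)c6)c(OC(C)=O)c5)c(OC(C)=O)c4)c(OC(C)=O)c3)c(OC(C)=O)c2)c(OC(C)=O)c1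
A1 | alternative 1 | [CpRu(2,5-dichloro-1,3-dimethoxybenzene)]PF6 | COc1cc(Cl)cc(OC)c1Cl.[Ru+2].c1cc[cH-]c1.F[P-](F)(F)(F)(F)F
A2 | alternative 1 | 2,6-dimethoxy-4-(2,4,6-trimethoxyphenoxy)phenol (AB dimer phenol, hydroxyl at B4) | COc1cc(OC)c(Oc2cc(OC)c(O)c(OC)c2)c(OC)c1
A3 | alternative 1 | 2-(benzyloxy)-3,4,5-trimethoxyphenol (ring D unit, hydroxyl at D1) | Oc1cc(OC)c(OC)c(OC)c1OCc1ccccc1
A4 | alternative 1 | cyclopentadienylruthenium hexafluorophosphate complex of the permethylated ABCD tetramer with benzyloxy at D6 | COc1cc(OC)c(Oc2cc(OC)c(Oc3cc(OC)c(Oc4cc(OC)c(OC)c(OC)c4OCc5ccccc5)c(OC)c3)c(OC)c2)c(OC)c1.[Ru+2].c1cc[cH-]c1.F[P-](F)(F)(F)(F)F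
A5 | alternative 2 | methyl 6-[4-(benzyloxy)-3,5-dimethoxyphenoxy]-3,5-dioxohexanoate | COC(=O)CC(=O)CC(=O)COc1cc(OC)c(OCc2ccccc2)c(OC)c1
A6 | alternative 2 | 2-[4-(benzyloxy)-3,5-dimethoxyphenoxy]benzene-1,3,5-triol (AB dimer) | Oc1cc(O)c(Oc2cc(OC)c(OCc3ccccc3)c(OC)c2)c(O)c1
A7 | alternative 3 | 4-(benzyloxy)-2,6-dimethoxyphenyl 3,5-dimethoxy-4-[(3,4,5-trimethoxybenzoyl)oxy]benzoate (depside) | COc1cc(C(=O)Oc2c(OC)cc(C(=O)Oc3c(OC)cc(OCc4ccccc4)cc3OC)cc2OC)cc(OC)c1OC
A8 | alternative 3 | 5-(benzyloxy)-2-[3,5-dimethoxy-4-(3,4,5-trimethoxyphenoxy)phenoxy]-1,3-dimethoxybenzene (EFG trimer, benzyloxy at E1) | COc1cc(Oc2c(OC)cc(Oc3c(OC)cc(OCc4ccccc4)cc3OC)cc2OC)cc(OC)c1OC
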